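Divide the rate of other capture product by the rate of target: if one dissolved species feeds both captures, the dissolving solid and the clock cancel, and the ratio is a constant times second nucleophile over first nucleophile.

common to all: solid substrate 0.050 M

| run | first nucleophile | second nucleophile | remark | time |
|---|---|---|---|---|
| east | 0.10 M | 0.027 M | run made earlier |  |
| north | 0.10 M | 0.060 M | run made earlier |  |
| flask | 0.100 M | 0.0400 M |  | 5.0 h |

| run | time / h | other capture product / % | target / % |
|---|---|---|---|
| east | 0.417 | 32.0 | 7.7 |
| east | 0.833 | 50.8 | 21.6 |
| east | 1.33 | 53.7 | 45.7 |
| east | 1.50 | 53.6 | 46.0 |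
| east | 2.00 | 53.5 | 46.1 |
| east | 2.50 | 54.2 | 46.0 |
| east | 3.00 | 54.1 | 45.8 |
| north | 0.167 | 13.8 | 1.3 |
| north | 0.500 | 45.1 | 3.7 |
| north | 0.833 | 74.9 | 7.0 |
| north | 1.33 | 89.2 | 10.3 |
| north | 2.00 | 89.3 | 10.7 |
| north | 2.50 | 90.1 | 11.3 |
| north | 3.00 | 89.6 | 10.8 |

(each reading ± 0.5 percentage points)

- solid, in amounts per volume of the solution: solid substrate
- what was read earlier has a scatter of 0.5 percentage points, one standard deviation
- at the start none of the solid substrate is in solution

- ratio of other capture product to target at 80 s
- ratio of other capture product to target at 5.0 h

The north run ends at 3.00 h with 89.6% other capture product and 10.8% target, which leaves fractions 25.3% of second and 94.6% of first nucleophile. That gives a reading of 24.7 for the selectivity factor, the logarithm of the one fraction divided by the logarithm of the other.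

In the first instants of the flask both nucleophiles stand near their charges, so this reckoning puts the ratio at 80 s at 9.89. In the middle of the flask, by this reading, the logarithm of the second nucleophile's fraction falls 24.7 times as fast as that of the first, so the ratio slides down. The north run's two products sum to 100% of its charge, so this reckoning lets the two products share the flask's charge at the end. The flask's second nucleophile covers 80.0% of the solid charge, so on that sharing target takes at least 20.0%. Feeding that share through the rule gives 25.9% target, and a second pass gives 22.6%, so this reckoning brackets the final ratio between 2.86 and 3.42.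

The forecast says 9.8 and 3.2, on the ground that “both products capture the same dissolved substrate”.

The flask gives 9.66 and 3.22.

    starting material ⇌ intermediate (K = 0.0170, k = 0.0293 s⁻¹)
    first nucleophile + intermediate → target (k = 6.37 L mol⁻¹ s⁻¹)
    second nucleophile + intermediate → other capture product (k = 155 L mol⁻¹ s⁻¹)
    starting material → decomposition product (k = 3.52 × 10⁻⁶ s⁻¹)
    solid substrate ⇌ starting material, rate k5*(cs5 - [starting material]) while solid is left; crystals form when [starting material] > cs5 (solubility = 2.20 mM, k = 0.00877 s⁻¹)

With 88% of first nucleophile left, the rule leaves 4.42% of second; the flask holds 4.6%. For the neighbour flask with 0.016 M of second nucleophile the same reckoning puts the ratio at 80 s at 3.96, and the simulation gives 3.84. Its second nucleophile covers 32.0% of the solid charge. If target takes the rest, first nucleophile falls to 66.0%, and the rule leaves hardly any second nucleophile. That neighbour ends with 32.0% other capture product against 68.0% target, a ratio of 0.471.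

All runs are simulated on assumed constants; the scatter is artificial.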